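**Retrosynthetic overview**
- Target ⇒ primary acetate from the silyl ether, and the C8 carbinol from methyl addition to a cis-fused decalin-8-one.
- Key disconnection C9–C10: one-carbon ring expansion of a cis-hydrindan-1-one, in which the quaternary ring-fusion carbon shifts 1,2 onto a chiral lithiated benzoate carbon that already carries the whole side chain.
- Hydrindanone ⇐ hydromethylation of an exocyclic methylene ⇐ intramolecular enolate alkylation (closes ring A, cis) ⇐ Cu-catalysed asymmetric conjugate addition of a vinylalane from 5-chloropent-1-yne to 2-methylcyclopent-2-enone.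
- Side chain ⇐ pent-4-yn-1-ol by benzoylation, Zr-catalysed carboalumination with formaldehyde trapping (E-alkene), and silylation.
- Ring order: five-membered ring (purchased), then ring A (alkylation), then ring B (ring expansion of the five-membered ring).

Assumption: the SMILES is taken literally, i.e. a cis-fused labdane (H-5 and the angular methyl on the same face, C8 hydroxyl cis to the C9 side chain), (1R,2S,4aR,8aS) in decalin numbering; labdane numbering (C5, C8, C9, C10) is used in the comments.

**Step 1**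
Reactants: 1 5-chloropent-1-yne; 2 2-methylcyclopent-2-en-1-one
Product: 4 (3S)-3-(5-chloropent-1-en-2-yl)-2-methylcyclopentan-1-one, via diisobutyl(5-chloropent-1-en-2-yl)alane 3 (not isolated)
Conditions: i-Bu2AlH, Ni(dppp)Cl2 (3 mol%), THF, 0 to 22 °C; then 2, Cu(OTf)2 (5 mol%), chiral phosphinamine ligand (SimplePhos type, antipode giving 3S, 10 mol%), Et2O/THF, −30 °C; aq. NH4Cl
Reagents that add atoms: none
Why: Ni-catalysed α-selective hydroalumination gives the internal vinylalane, and its Cu-catalysed asymmetric conjugate addition to the β-unsubstituted enone sets C3 (the future C5) as S under ligand control, while C2 stays an epimer mixture that is re-enolised in step 2.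

**Step 2**
Reactants: 4 (3S)-3-(5-chloropent-1-en-2-yl)-2-methylcyclopentan-1-one
Product: 5 (3aR,7aS)-7a-methyl-4-methylideneoctahydro-1H-inden-1-one
Conditions: KOtBu, t-BuOH/THF, 0 to 50 °C
Reagents that add atoms: none
Why: Intramolecular enolate C-alkylation (6-exo-tet) through the more substituted enolate closes ring A, and because the three-carbon tether can only reach the enolate face it is attached to, the quaternary carbon forms cis to the ring-fusion hydrogen (7aS).

**Step 3**
Reactants: 5 (3aR,7aS)-7a-methyl-4-methylideneoctahydro-1H-inden-1-one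
Product: 7 (3aR,7aS)-4,4,7a-trimethyloctahydro-1H-inden-1-one, via N'-alkylated methanesulfonohydrazide 6 (not isolated)
Conditions: Fe(acac)3 (30 mol%), PhSiH3, CH2=N–NHSO2Me, THF/MeOH, 25 °C; then MeOH, 60 °C
Reagents that add atoms: formaldehyde N-mesylhydrazone, C=NNS(C)(=O)=O
Why: Hydrogen-atom-transfer hydromethylation (Mukaiyama-type radical hydrofunctionalisation): Markovnikov H-atom transfer gives the tertiary radical, which adds to the hydrazone carbon, and heating expels sulfinate and N2 to leave the second methyl, with no new stereocentre.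

**Step 4**
Reactants: 8 pent-4-yn-1-ol
Product: 9 pent-4-yn-1-yl 2,4,6-triisopropylbenzoate
Conditions: 2,4,6-triisopropylbenzoyl chloride, Et3N, DMAP (cat.), CH2Cl2, 40 °C
Reagents that add atoms: 2,4,6-triisopropylbenzoyl chloride, CC(C)c1cc(C(C)C)c(C(Cl)=O)c(C(C)C)c1
Why: Acylation of the primary alcohol gives the hindered benzoate, which survives organometallics, directs α-lithiation later and can act as a leaving group.

**Step 5**
Reactants: 9 pent-4-yn-1-yl 2,4,6-triisopropylbenzoate
Product: 12 (4E)-6-hydroxy-4-methylhex-4-en-1-yl 2,4,6-triisopropylbenzoate, via (E)-alkenyl(dimethyl)alane 10 (not isolated), via lithium butyl(dimethyl)alkenylalanate 11 (not isolated)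
Conditions: Me3Al, Cp2ZrCl2 (20 mol%), CH2Cl2, 0 to 23 °C; evaporate; n-BuLi, THF, −78 °C; (CH2O)n, −78 to 23 °C; aqueous work-up
Reagents that add atoms: trimethylaluminium, C[Al](C)C; paraformaldehyde (as formaldehyde), C=O
Why: Negishi Zr-catalysed syn-carboalumination puts methyl on the internal carbon and aluminium on the terminus, which fixes the E geometry, and the alanate adds to formaldehyde with retention to give the allylic alcohol.

**Step 6**
Reactants: 12 (4E)-6-hydroxy-4-methylhex-4-en-1-yl 2,4,6-triisopropylbenzoate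
Product: 13 (4E)-6-{[tert-butyl(dimethyl)silyl]oxy}-4-methylhex-4-en-1-yl 2,4,6-triisopropylbenzoate
Conditions: TBSCl, imidazole, DMF, 23 °C
Reagents that add atoms: tert-butyldimethylsilyl chloride, CC(C)(C)[Si](C)(C)Cl
Why: Standard silylation protects the allylic hydroxyl against s-BuLi and MeLi.

**Step 7**
Reactants: 13 (4E)-6-{[tert-butyl(dimethyl)silyl]oxy}-4-methylhex-4-en-1-yl 2,4,6-triisopropylbenzoate; 7 (3aR,7aS)-4,4,7a-trimethyloctahydro-1H-inden-1-one
Product: 16 (1R,4aR,8aS)-1-[(3E)-5-{[tert-butyl(dimethyl)silyl]oxy}-3-methylpent-3-en-1-yl]-5,5,8a-trimethyloctahydronaphthalen-2(1H)-one, via (S)-α-lithiated benzoate sparteine complex 14 (not isolated), via lithium alkoxide adduct 15 (not isolated)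
Conditions: s-BuLi, (−)-sparteine, Et2O, −78 °C, 5 h; 7, −78 °C; then Et2AlCl (3 equiv), −78 to 0 °C; pH 7 buffer
Reagents that add atoms: none
Why: Proposed new method: sparteine-mediated deprotonation gives the configurationally stable (S)-α-lithiated benzoate, which adds to the ketone with retention; after transmetallation to aluminium the tertiary alkoxide pushes the antiperiplanar, more substituted α-carbon (quaternary C10) onto the carbinyl carbon with inversion while the Lewis-acid-bound carboxylate leaves (semipinacol 1,2-shift), so the cyclopentanone becomes the cyclohexanone, C9–C10 forms with retention at C10, and C9 is set R by the reagent whichever carbinol epimer forms; the closest known reactions are the 1,2-metallate shift of boronates made from the same lithiated benzoates (Matteson–Aggarwal homologation), the organoaluminium-promoted shift of β-mesyloxy alcohols (Suzuki–Tsuchihashi) and β-oxido carbenoid ring enlargement (Nozaki–Yamamoto).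

**Step 8**
Reactants: 16 (1R,4aR,8aS)-1-[(3E)-5-{[tert-butyl(dimethyl)silyl]oxy}-3-methylpent-3-en-1-yl]-5,5,8a-trimethyloctahydronaphthalen-2(1H)-one
Product: 17 (1R,2S,4aR,8aS)-1-[(3E)-5-{[tert-butyl(dimethyl)silyl]oxy}-3-methylpent-3-en-1-yl]-2,5,5,8a-tetramethyldecahydronaphthalen-2-ol
Conditions: MeLi, CeCl3, THF, −78 °C; aq. NH4Cl
Reagents that add atoms: methyllithium, [Li]C
Why: 1,2-Addition of the weakly basic organocerium (Imamoto conditions) avoids enolisation and C9 epimerisation, and methyl is expected to enter trans to the adjacent C9 chain, from the face opposite the chain and the angular methyl, giving the 8-hydroxyl cis to the chain (2S).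

**Step 9**
Reactants: 17 (1R,2S,4aR,8aS)-1-[(3E)-5-{[tert-butyl(dimethyl)silyl]oxy}-3-methylpent-3-en-1-yl]-2,5,5,8a-tetramethyldecahydronaphthalen-2-ol
Product: 19 (2E)-5-[(1R,2S,4aR,8aS)-2-hydroxy-2,5,5,8a-tetramethyldecahydronaphthalen-1-yl]-3-methylpent-2-en-1-yl acetate, via primary allylic alcohol 18 (not isolated)
Conditions: Bu4NF, THF, 0 °C; then pyridine, Ac2O, 0 to 23 °C
Reagents that add atoms: acetic anhydride, CC(=O)OC(C)=O
Why: Fluoride desilylation followed by acetylation of the primary allylic hydroxyl only, since the hindered tertiary alcohol does not acylate under pyridine/Ac2O at this temperature.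

**Compound list**
1 | 5-chloropent-1-yne | C#CCCCCl | starting material
2 | 2-methylcyclopent-2-en-1-one | CC1=CCCC1=O | starting material
3 | diisobutyl(5-chloropent-1-en-2-yl)alane | C=C(CCCCl)[Al](CC(C)C)CC(C)C | intermediate
4 | (3S)-3-(5-chloropent-1-en-2-yl)-2-methylcyclopentan-1-one (both C2 epimers) | CC1C(=O)CC[C@@H]1C(=C)CCCCl | intermediate
5 | (3aR,7aS)-7a-methyl-4-methylideneoctahydro-1H-inden-1-one (cis-fused) | C[C@]12CCCC(=C)[C@H]1CCC2=O | intermediate
6 | N'-{[(3aR,7aS)-4,7a-dimethyl-1-oxooctahydro-1H-inden-4-yl]methyl}methanesulfonohydrazide (both C4 epimers) | C[C@]12CCCC(C)(CNNS(C)(=O)=O)[C@H]1CCC2=O | intermediate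
7 | (3aR,7aS)-4,4,7a-trimethyloctahydro-1H-inden-1-one (cis-fused) | C[C@]12CCCC(C)(C)[C@H]1CCC2=O | intermediate
8 | pent-4-yn-1-ol | C#CCCCO | starting material
9 | pent-4-yn-1-yl 2,4,6-triisopropylbenzoate | C#CCCCOC(=O)c1c(C(C)C)cc(C(C)C)cc1C(C)C | intermediate
10 | dimethyl[(1E)-2-methyl-5-(2,4,6-triisopropylbenzoyloxy)pent-1-en-1-yl]alane | C[Al](C)/C=C(\C)CCCOC(=O)c1c(C(C)C)cc(C(C)C)cc1C(C)C | intermediate
11 | lithium butyl(dimethyl)[(1E)-2-methyl-5-(2,4,6-triisopropylbenzoyloxy)pent-1-en-1-yl]alanate | [Li+].CCCC[Al-](C)(C)/C=C(\C)CCCOC(=O)c1c(C(C)C)cc(C(C)C)cc1C(C)C | intermediate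
12 | (4E)-6-hydroxy-4-methylhex-4-en-1-yl 2,4,6-triisopropylbenzoate | OC/C=C(\C)CCCOC(=O)c1c(C(C)C)cc(C(C)C)cc1C(C)C | intermediate
13 | (4E)-6-{[tert-butyl(dimethyl)silyl]oxy}-4-methylhex-4-en-1-yl 2,4,6-triisopropylbenzoate | CC(C)(C)[Si](C)(C)OC/C=C(\C)CCCOC(=O)c1c(C(C)C)cc(C(C)C)cc1C(C)C | intermediate
14 | [(1S,4E)-6-{[tert-butyl(dimethyl)silyl]oxy}-4-methyl-1-(2,4,6-triisopropylbenzoyloxy)hex-4-en-1-yl]lithium, as its (−)-sparteine complex | [Li][C@H](OC(=O)c1c(C(C)C)cc(C(C)C)cc1C(C)C)CC/C(C)=C/CO[Si](C)(C)C(C)(C)C | intermediate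
15 | lithium alkoxide of (1R,4E)-6-{[tert-butyl(dimethyl)silyl]oxy}-1-[(3aR,7aS)-1-hydroxy-4,4,7a-trimethyloctahydro-1H-inden-1-yl]-4-methylhex-4-en-1-yl 2,4,6-triisopropylbenzoate (both carbinol epimers) | CC(C)(C)[Si](C)(C)OC/C=C(\C)CC[C@@H](OC(=O)c1c(C(C)C)cc(C(C)C)cc1C(C)C)C2(O[Li])CC[C@@H]3C(C)(C)CCC[C@]23C | intermediate
16 | (1R,4aR,8aS)-1-[(3E)-5-{[tert-butyl(dimethyl)silyl]oxy}-3-methylpent-3-en-1-yl]-5,5,8a-trimethyloctahydronaphthalen-2(1H)-one (cis-fused, side chain cis to the angular methyl) | CC(C)(C)[Si](C)(C)OC/C=C(\C)CC[C@@H]1[C@@]2(C)CCCC(C)(C)[C@H]2CCC1=O | intermediate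
17 | (1R,2S,4aR,8aS)-1-[(3E)-5-{[tert-butyl(dimethyl)silyl]oxy}-3-methylpent-3-en-1-yl]-2,5,5,8a-tetramethyldecahydronaphthalen-2-ol | CC(C)(C)[Si](C)(C)OC/C=C(\C)CC[C@@H]1[C@@]2(C)CCCC(C)(C)[C@H]2CC[C@]1(C)O | intermediate
18 | (2E)-5-[(1R,2S,4aR,8aS)-2-hydroxy-2,5,5,8a-tetramethyldecahydronaphthalen-1-yl]-3-methylpent-2-en-1-ol | OC/C=C(\C)CC[C@@H]1[C@@]2(C)CCCC(C)(C)[C@H]2CC[C@]1(C)O | intermediate
19 | (2E)-5-[(1R,2S,4aR,8aS)-2-hydroxy-2,5,5,8a-tetramethyldecahydronaphthalen-1-yl]-3-methylpent-2-en-1-yl acetate (CNP0268033.2) | CC(=O)OC/C=C(\C)CC[C@@H]1[C@@]2(C)CCCC(C)(C)[C@H]2CC[C@]1(C)O | target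

**Step count and risks**
Total: 9 steps. Longest linear sequence: 6 steps (1, 2, 3, 7, 8, 9; the side-chain branch 4, 5, 6, 7, 8, 9 is equally long).

Most likely to fail, first: step 7, the new ring expansion. The carboxylate may leave too slowly, the alkoxide may close to an epoxide instead, or the CH2 carbon may migrate in place of the quaternary one. The fallback uses known chemistry only and sets out from 13 and 7. The same lithiation and ketone addition is run but quenched with NH4Cl, and β-hydroxy benzoate F1 is isolated. LiAlH4 in THF at reflux cleaves the hindered ester to diol F2. MsCl and Et3N at −20 °C sulfonylate only the secondary hydroxyl to give mesylate F3. Et3Al in CH2Cl2 at −78 °C then triggers the established stereospecific organoaluminium-promoted 1,2-shift, and the route is rejoined at 16. In either version the minor enantiomers of 7 and 14 end up mainly as diastereomers of 16, which chromatography removes, so the enantiomeric purity of 16 rises above that of its precursors.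

Second: step 8, the facial selectivity at C8. The target is a strained cis-decalin. The face opposite the chain is also the concave face under ring A, so the organocerium could enter from the other side and give the C8 epimer. The fallback sets out from 16 and delivers oxygen instead of carbon to the accessible face. Methylenation with Zn, CH2Br2 and TiCl4 (Lombardo) gives methylidene decalin F4 without epimerising C9. Mukaiyama hydration (Co(acac)2, PhSiH3, O2, then PPh3) is selective for the 1,1-disubstituted alkene over the trisubstituted allylic ether and gives the tertiary alcohol of opposite C8 configuration to that from direct methyl addition. The route is rejoined at 17.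

Third: step 1. An α-branched alkenylalane on an α-methyl enone is an untested pairing and may give low conversion or low ee. The fallback sets out from 1, converted into alane 3 as before, and uses the better-precedented acceptor cyclopent-2-en-1-one F5 under the same type of Cu catalysis. The aluminium enolate is trapped with TMSOTf as silyl enol ether F6. MeLi then releases the lithium enolate, which MeI methylates regiospecifically at C2. The route is rejoined at 4.

**Further compounds**
F1 | step 7 | (1R,4E)-6-{[tert-butyl(dimethyl)silyl]oxy}-1-[(3aR,7aS)-1-hydroxy-4,4,7a-trimethyloctahydro-1H-inden-1-yl]-4-methylhex-4-en-1-yl 2,4,6-triisopropylbenzoate (both carbinol epimers) | CC(C)(C)[Si](C)(C)OC/C=C(\C)CC[C@@H](OC(=O)c1c(C(C)C)cc(C(C)C)cc1C(C)C)C2(O)CC[C@@H]3C(C)(C)CCC[C@]23C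
F2 | step 7 | (1R,4E)-6-{[tert-butyl(dimethyl)silyl]oxy}-1-[(3aR,7aS)-1-hydroxy-4,4,7a-trimethyloctahydro-1H-inden-1-yl]-4-methylhex-4-en-1-ol (both carbinol epimers) | CC(C)(C)[Si](C)(C)OC/C=C(\C)CC[C@@H](O)C1(O)CC[C@@H]2C(C)(C)CCC[C@]12C
F3 | step 7 | (1R,4E)-6-{[tert-butyl(dimethyl)silyl]oxy}-1-[(3aR,7aS)-1-hydroxy-4,4,7a-trimethyloctahydro-1H-inden-1-yl]-4-methylhex-4-en-1-yl methanesulfonate (both carbinol epimers) | CC(C)(C)[Si](C)(C)OC/C=C(\C)CC[C@@H](OS(C)(=O)=O)C1(O)CC[C@@H]2C(C)(C)CCC[C@]12C
F4 | step 8 | tert-butyl(dimethyl){[(2E)-3-methyl-5-[(1S,4aR,8aS)-5,5,8a-trimethyl-2-methylidenedecahydronaphthalen-1-yl]pent-2-en-1-yl]oxy}silane (same spatial arrangement as 16) | CC(C)(C)[Si](C)(C)OC/C=C(\C)CC[C@@H]1[C@@]2(C)CCCC(C)(C)[C@H]2CCC1=C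
F5 | step 1 | cyclopent-2-en-1-one (purchased) | O=C1C=CCC1
F6 | step 1 | {[(3S)-3-(5-chloropent-1-en-2-yl)cyclopent-1-en-1-yl]oxy}trimethylsilane | C[Si](C)(C)OC1=C[C@@H](C(=C)CCCCl)CC1
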